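**Retrosynthetic overview**

- The route rests on the central ring (ring B), a benzene-1,3,5-triol whose other three carbons carry two arylmethyl groups and one bromine. Oxygen on alternate carbons is the pattern of a folded 3,5-dioxo diester chain, and the brominated carbon corresponds to the chain-end methylene, so it is carried as C–CO2Me.
- Vidalol B ⇐ BBr3 cleavage of the four methyl ethers ⇐ bromination at the single C–H of ring B ⇐ hydrolysis and decarboxylation of the ring-B methyl ester.
- Ring-B ester ⇐ Claisen closure (chain C6 onto the C1 ester) of dimethyl 2,4-bis(arylmethyl)-3,5-dioxoheptanedioate. Ring B is the only ring formed; rings A and C are bought as 5-bromovanillin.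
- Dioxo diester ⇐ acylation of a bis(silyl) dienol ether at its terminal carbon by methyl malonyl chloride ⇐ methyl acetoacetate benzylated at C4 (dianion) and at C2 (enolate).
- Benzyl bromide ⇐ 5-bromovanillin by ring bromination, O-methylation, reduction and bromide formation.

Key step: step 10

Remark: the doubly benzylated keto ester and the dioxo diester are carried as stereoisomer (and keto–enol) mixtures, and the silyl enol ether geometries are not controlled; all of this is erased when ring B aromatises, so these SMILES carry no configuration. The target has no stereocentre.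

**Route**

Step 1
Reactants: 1 5-bromovanillin (3-bromo-4-hydroxy-5-methoxybenzaldehyde)
Product: 2 2,3-dibromo-4-hydroxy-5-methoxybenzaldehyde (5,6-dibromovanillin)
Conditions: Br2 (1.1 equiv), Fe powder (cat.), NaOAc, AcOH, rt
Reagents that add atoms: bromine, BrBr
Why: Electrophilic aromatic bromination; the methoxy group directs para, and that position is the only open one not wedged between CHO and OMe, so the second bromine should enter next to the first.

Step 2
Reactants: 2 2,3-dibromo-4-hydroxy-5-methoxybenzaldehyde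
Product: 3 2,3-dibromo-4,5-dimethoxybenzaldehyde
Conditions: MeI, K2CO3, DMF, rt
Reagents that add atoms: iodomethane, CI
Why: Williamson ether synthesis; the acidic phenol, flanked by Br and OMe, is O-methylated by SN2 on MeI.

Step 3
Reactants: 3 2,3-dibromo-4,5-dimethoxybenzaldehyde
Product: 4 (2,3-dibromo-4,5-dimethoxyphenyl)methanol
Conditions: NaBH4, MeOH/THF, 0 °C
Reagents that add atoms: none
Why: Hydride reduction of an aryl aldehyde by NaBH4; aryl bromides and ethers are inert.

Step 4
Reactants: 4 (2,3-dibromo-4,5-dimethoxyphenyl)methanol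
Product: 5 2,3-dibromo-1-(bromomethyl)-4,5-dimethoxybenzene
Conditions: PBr3, CH2Cl2, 0 °C → rt
Reagents that add atoms: phosphorus tribromide, BrP(Br)Br
Why: Alcohol-to-bromide conversion with PBr3 (SN2 displacement of the bromophosphite), which is facile at a benzylic carbon.

Step 5
Reactants: 6 methyl acetoacetate; 5 2,3-dibromo-1-(bromomethyl)-4,5-dimethoxybenzene
Product: 8 methyl 5-(2,3-dibromo-4,5-dimethoxyphenyl)-3-oxopentanoate, via the sodium lithium dianion of methyl acetoacetate 7 (not isolated)
Conditions: NaH (1.1 equiv), THF, 0 °C; n-BuLi (1.0 equiv), 0 °C; then 5 (0.9 equiv), 0 °C → rt; aq. HCl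
Reagents that add atoms: none
Why: Weiler dianion alkylation; the more basic terminal (C4) carbanion attacks the benzylic bromide by SN2, and since n-BuLi is consumed before 5 is added no bromine–lithium exchange should touch the aryl bromides.

Step 6
Reactants: 8 methyl 5-(2,3-dibromo-4,5-dimethoxyphenyl)-3-oxopentanoate; 5 2,3-dibromo-1-(bromomethyl)-4,5-dimethoxybenzene
Product: 9 methyl 2-(2,3-dibromo-4,5-dimethoxybenzyl)-5-(2,3-dibromo-4,5-dimethoxyphenyl)-3-oxopentanoate (racemic)
Conditions: K2CO3, acetone, reflux (8 in slight excess)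
Reagents that add atoms: none
Why: Acetoacetic ester C-alkylation; K2CO3 deprotonates only C2, and a small excess of 8 limits double alkylation.

Step 7
Reactants: 9 methyl 2-(2,3-dibromo-4,5-dimethoxybenzyl)-5-(2,3-dibromo-4,5-dimethoxyphenyl)-3-oxopentanoate
Product: 10 methyl 2-(2,3-dibromo-4,5-dimethoxybenzyl)-5-(2,3-dibromo-4,5-dimethoxyphenyl)-3-(trimethylsilyloxy)pent-2-enoate (crude, geometry not controlled)
Conditions: Me3SiCl, Et3N, toluene, rt; filter, concentrate
Reagents that add atoms: chlorotrimethylsilane, C[Si](C)(C)Cl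
Why: Soft enolisation and O-silylation of the β-keto ester (silyl enol ether formation); this is the standard first stage towards 1,3-bis(silyloxy)dienes, also for 2-alkyl acetoacetates.

Step 8
Reactants: 10 methyl 2-(2,3-dibromo-4,5-dimethoxybenzyl)-5-(2,3-dibromo-4,5-dimethoxyphenyl)-3-(trimethylsilyloxy)pent-2-enoate
Product: 11 1-methoxy-2-(2,3-dibromo-4,5-dimethoxybenzyl)-5-(2,3-dibromo-4,5-dimethoxyphenyl)-1,3-bis(trimethylsilyloxy)penta-1,3-diene (crude, used at once)
Conditions: LDA (LiN(i-Pr)2), THF, −78 °C; Me3SiCl, −78 °C → rt; concentrate, take up in hexane, filter under Ar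
Reagents that add atoms: chlorotrimethylsilane, C[Si](C)(C)Cl
Why: Kinetic γ-deprotonation of the β-silyloxy enoate to the extended dienolate and O-silylation (Chan-type diene preparation); LDA does not exchange aryl bromides, and neither ring has a hydrogen ortho to bromine, so no aryne can form.

Step 9
Reactants: 11 1-methoxy-2-(2,3-dibromo-4,5-dimethoxybenzyl)-5-(2,3-dibromo-4,5-dimethoxyphenyl)-1,3-bis(trimethylsilyloxy)penta-1,3-diene; 12 methyl malonyl chloride (methyl 3-chloro-3-oxopropanoate)
Product: 13 dimethyl 2,4-bis(2,3-dibromo-4,5-dimethoxybenzyl)-3,5-dioxoheptanedioate (mixture of diastereomers and tautomers)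
Conditions: CH2Cl2, −78 → 20 °C; then aq. HCl
Reagents that add atoms: none
Why: Vinylogous Mukaiyama-type C-acylation of a 1,3-bis(silyl enol ether) by an acid chloride at the terminal diene carbon with loss of Me3SiCl, a known entry to 3,5-dioxo esters; the acidic work-up removes the remaining silyl group.

Step 10
Reactants: 13 dimethyl 2,4-bis(2,3-dibromo-4,5-dimethoxybenzyl)-3,5-dioxoheptanedioate
Product: 14 methyl 3,5-bis(2,3-dibromo-4,5-dimethoxybenzyl)-2,4,6-trihydroxybenzoate
Conditions: NaOMe (4 equiv), MeOH, rt → 65 °C, Ar; then aq. HCl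
Reagents that add atoms: none
Why: NaOMe deprotonates 13 at C4 and then at the C6 methylene between the C5 ketone and the C7 ester; the C6 carbanion attacks the C1 ester carbonyl, methoxide leaves, and the cyclic triketo ester enolises to the benzene-1,3,5-triol, held as its phenoxide until acidification. The closest known reaction type is the Claisen (Dieckmann-type) cyclisation of 3,5-dioxo esters to 2,4,6-trihydroxybenzoates. Ring B is closed in a 6-exo-trig (enolate-exo) mode, forming the bond between the ester-bearing carbon and a neighbouring oxygen-bearing carbon. No stereocentre is created, and the two epimerisable centres of 13 (C2 and C4) become sp2 ring carbons. The step needs C- rather than O-acylation and the C6→C1 rather than the C2→C7 direction; the substrate secures this because C6 is the only nucleophilic carbon carrying two hydrogens, so only its adduct can aromatise, whereas the C2→C7 adduct (quaternary carbon) and any 4-hydroxy-2-pyranone from O-attack should be reopened by methoxide and fed back. Aromatisation is therefore the thermodynamic sink under reversible alkoxide conditions, and using methoxide with methyl esters avoids ester scrambling.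

Step 11
Reactants: 14 methyl 3,5-bis(2,3-dibromo-4,5-dimethoxybenzyl)-2,4,6-trihydroxybenzoate
Product: 16 2,4-bis(2,3-dibromo-4,5-dimethoxybenzyl)benzene-1,3,5-triol, via the free carboxylic acid 15 (not isolated)
Conditions: NaOH (2 M aq., degassed), MeOH, reflux, Ar; then aq. HCl, 60 °C
Reagents that add atoms: none
Why: Saponification followed on acidification by decarboxylation of the 2,4,6-trihydroxybenzoic acid through its β-keto acid tautomer (classical hydrolysis–decarboxylation of phloroglucinol carboxylates); aryl bromides and methyl ethers are inert to aqueous hydroxide.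

Step 12
Reactants: 16 2,4-bis(2,3-dibromo-4,5-dimethoxybenzyl)benzene-1,3,5-triol
Product: 17 2-bromo-4,6-bis(2,3-dibromo-4,5-dimethoxybenzyl)benzene-1,3,5-triol
Conditions: NBS (1.0 equiv), THF, −78 → 0 °C
Reagents that add atoms: N-bromosuccinimide, O=C1CCC(=O)N1Br
Why: Electrophilic aromatic bromination at the single C–H of ring B, the carbon freed by loss of the ester; it is activated by three hydroxyl groups and should far outrun the lone C–H of rings A and C.

Step 13
Reactants: 17 2-bromo-4,6-bis(2,3-dibromo-4,5-dimethoxybenzyl)benzene-1,3,5-triol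
Product: 18 vidalol B (2-bromo-4,6-bis(2,3-dibromo-4,5-dihydroxybenzyl)benzene-1,3,5-triol)
Conditions: BBr3 (10 equiv), CH2Cl2, −78 °C → rt; then ice water
Reagents that add atoms: none
Why: BBr3 cleavage of aryl methyl ethers (Lewis acid complexation, SN2 demethylation by bromide, hydrolysis of the aryl borates on work-up); the four methoxy groups should fall together and the C–Br bonds are untouched.

**Compound list**

1 | 5-bromovanillin | COc1cc(C=O)cc(Br)c1O | starting material
2 | 2,3-dibromo-4-hydroxy-5-methoxybenzaldehyde | COc1cc(C=O)c(Br)c(Br)c1O | intermediate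
3 | 2,3-dibromo-4,5-dimethoxybenzaldehyde | COc1cc(C=O)c(Br)c(Br)c1OC | intermediate
4 | (2,3-dibromo-4,5-dimethoxyphenyl)methanol | COc1cc(CO)c(Br)c(Br)c1OC | intermediate
5 | 2,3-dibromo-1-(bromomethyl)-4,5-dimethoxybenzene | COc1cc(CBr)c(Br)c(Br)c1OC | intermediate
6 | methyl acetoacetate | COC(=O)CC(C)=O | starting material
7 | sodium lithium dianion of methyl acetoacetate | C=C([O-])C=C([O-])OC.[Na+].[Li+] | intermediate (not isolated)
8 | methyl 5-(2,3-dibromo-4,5-dimethoxyphenyl)-3-oxopentanoate | COC(=O)CC(=O)CCc1cc(OC)c(OC)c(Br)c1Br | intermediate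
9 | methyl 2-(2,3-dibromo-4,5-dimethoxybenzyl)-5-(2,3-dibromo-4,5-dimethoxyphenyl)-3-oxopentanoate | COC(=O)C(Cc1cc(OC)c(OC)c(Br)c1Br)C(=O)CCc1cc(OC)c(OC)c(Br)c1Br | intermediate
10 | methyl 2-(2,3-dibromo-4,5-dimethoxybenzyl)-5-(2,3-dibromo-4,5-dimethoxyphenyl)-3-(trimethylsilyloxy)pent-2-enoate | COC(=O)C(Cc1cc(OC)c(OC)c(Br)c1Br)=C(O[Si](C)(C)C)CCc1cc(OC)c(OC)c(Br)c1Br | intermediate
11 | 1-methoxy-2-(2,3-dibromo-4,5-dimethoxybenzyl)-5-(2,3-dibromo-4,5-dimethoxyphenyl)-1,3-bis(trimethylsilyloxy)penta-1,3-diene | COC(O[Si](C)(C)C)=C(Cc1cc(OC)c(OC)c(Br)c1Br)C(O[Si](C)(C)C)=CCc1cc(OC)c(OC)c(Br)c1Br | intermediate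
12 | methyl malonyl chloride | COC(=O)CC(Cl)=O | starting material
13 | dimethyl 2,4-bis(2,3-dibromo-4,5-dimethoxybenzyl)-3,5-dioxoheptanedioate | COC(=O)CC(=O)C(Cc1cc(OC)c(OC)c(Br)c1Br)C(=O)C(Cc1cc(OC)c(OC)c(Br)c1Br)C(=O)OC | intermediate
14 | methyl 3,5-bis(2,3-dibromo-4,5-dimethoxybenzyl)-2,4,6-trihydroxybenzoate | COC(=O)c1c(O)c(Cc2cc(OC)c(OC)c(Br)c2Br)c(O)c(Cc2cc(OC)c(OC)c(Br)c2Br)c1O | intermediate
15 | 3,5-bis(2,3-dibromo-4,5-dimethoxybenzyl)-2,4,6-trihydroxybenzoic acid | OC(=O)c1c(O)c(Cc2cc(OC)c(OC)c(Br)c2Br)c(O)c(Cc2cc(OC)c(OC)c(Br)c2Br)c1O | intermediate (not isolated)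
16 | 2,4-bis(2,3-dibromo-4,5-dimethoxybenzyl)benzene-1,3,5-triol | Oc1cc(O)c(Cc2cc(OC)c(OC)c(Br)c2Br)c(O)c1Cc1cc(OC)c(OC)c(Br)c1Br | intermediate
17 | 2-bromo-4,6-bis(2,3-dibromo-4,5-dimethoxybenzyl)benzene-1,3,5-triol | Oc1c(Br)c(O)c(Cc2cc(OC)c(OC)c(Br)c2Br)c(O)c1Cc1cc(OC)c(OC)c(Br)c1Br | intermediate
18 | vidalol B | Oc1cc(Cc2c(O)c(Br)c(O)c(Cc3cc(O)c(O)c(Br)c3Br)c2O)c(Br)c(Br)c1O | target

**Step count and risks**

Total step count: 13. Longest linear sequence: 13 steps (steps 1–13, from 5-bromovanillin).

Steps most likely to fail: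

1. Step 10 (key step). Methoxide may cleave the 2-substituted 1,3-diketone by intermolecular retro-Claisen fragmentation faster than the ring closes, or material may drain into a pyranone that reopens too slowly. The fallback sets out from 4 and comes back at 14. Purchased methyl 2,4,6-trihydroxybenzoate F1 is treated with alcohol 4 (2.2 equiv) and BF3·OEt2 in dioxane at rt → 50 °C. Friedel–Crafts benzylation by the para-methoxy-stabilised benzylic cation should give first methyl 3-(2,3-dibromo-4,5-dimethoxybenzyl)-2,4,6-trihydroxybenzoate F2 and then 14. The ester again occupies the future bromine site, so a third benzylation is excluded.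

2. Step 9. Methyl malonyl chloride may lose HCl to a ketene and oligomerise, and C-acylation of the congested, 2-substituted diene may be slow enough that protodesilylation back to 9 wins. The fallback sets out from 8 and 5 and comes back at 13; it forms the C3–C4 bond of 13 instead of C4–C5, so the diene carries no C2 substituent.
   - Purchased dimethyl malonate F3 is alkylated with 5 (NaH, THF) to dimethyl 2-(2,3-dibromo-4,5-dimethoxybenzyl)malonate F4.
   - F4 is half-saponified (KOH, 1 equiv, MeOH) to 2-(2,3-dibromo-4,5-dimethoxybenzyl)-3-methoxy-3-oxopropanoic acid F5.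
   - F5 is converted with (COCl)2 and catalytic DMF into methyl 2-(2,3-dibromo-4,5-dimethoxybenzyl)-3-chloro-3-oxopropanoate F6.
   - In parallel, 8 is silylated (Me3SiCl, Et3N) to methyl 5-(2,3-dibromo-4,5-dimethoxyphenyl)-3-(trimethylsilyloxy)pent-2-enoate F7, and then (LDA; Me3SiCl, THF, −78 °C) to 1-methoxy-5-(2,3-dibromo-4,5-dimethoxyphenyl)-1,3-bis(trimethylsilyloxy)penta-1,3-diene F8.
   - The terminal carbon of F8 is acylated by F6 (CH2Cl2, −78 → 20 °C, then aq. HCl) to give 13.

3. Step 12. The very electron-rich triol may be over-brominated or oxidatively dearomatised at the benzyl-bearing carbons, or bromine may enter the free position of ring A or C. The fallback sets out from 14 and comes back at 17. The ester is saponified as in step 11, but the mixture is acidified cold and acid 15 is isolated without heating. Br2 (1.0 equiv) in AcOH at 0–20 °C should then attack the carboxyl-bearing carbon ipso with loss of CO2 (bromodecarboxylation of a hydroxybenzoic acid), giving 17. The C–H triol 16 is never exposed to the brominating agent.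

**Further compounds**

F1 | step 10 | methyl 2,4,6-trihydroxybenzoate (bought, not made) | COC(=O)c1c(O)cc(O)cc1O
F2 | step 10 | methyl 3-(2,3-dibromo-4,5-dimethoxybenzyl)-2,4,6-trihydroxybenzoate | COC(=O)c1c(O)cc(O)c(Cc2cc(OC)c(OC)c(Br)c2Br)c1O
F3 | step 9 | dimethyl malonate (bought, not made) | COC(=O)CC(=O)OC
F4 | step 9 | dimethyl 2-(2,3-dibromo-4,5-dimethoxybenzyl)malonate | COC(=O)C(Cc1cc(OC)c(OC)c(Br)c1Br)C(=O)OC
F5 | step 9 | 2-(2,3-dibromo-4,5-dimethoxybenzyl)-3-methoxy-3-oxopropanoic acid | COC(=O)C(Cc1cc(OC)c(OC)c(Br)c1Br)C(O)=O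
F6 | step 9 | methyl 2-(2,3-dibromo-4,5-dimethoxybenzyl)-3-chloro-3-oxopropanoate | COC(=O)C(Cc1cc(OC)c(OC)c(Br)c1Br)C(Cl)=O
F7 | step 9 | methyl 5-(2,3-dibromo-4,5-dimethoxyphenyl)-3-(trimethylsilyloxy)pent-2-enoate | COC(=O)C=C(O[Si](C)(C)C)CCc1cc(OC)c(OC)c(Br)c1Br
F8 | step 9 | 1-methoxy-5-(2,3-dibromo-4,5-dimethoxyphenyl)-1,3-bis(trimethylsilyloxy)penta-1,3-diene | COC(O[Si](C)(C)C)=CC(O[Si](C)(C)C)=CCc1cc(OC)c(OC)c(Br)c1Br
F0 | step 12 | none | none
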